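Beside this flask stands a neighbour charged with 0.570 equiv of X, and the next run must choose between changing the hours and changing the charge.

D 0.25 M; X 0.950 equiv; J 0.0500 M; time 2.5 h

    D + X → D.X (k1 = 0.014 /M/s)
    D.X → L (k2 = 0.0013 /s)
    X + J → X.J (k3 = 0.26 /M/s)
    D.X → Q (k4 = 0.012 /s)

1. which holds at 2.5 h: what has brought the reaction to rest, or that it has not come to rest (it is still moving / all of D has reacted / X has run out first)
2. share of the D used up at 2.5 h
3. L at 2.5 h, in percent of the D charged
4. Q at 2.5 h, in percent of the D charged

- the reaction counts as stopped when no species that holds the D changes by six tenths of a point or more over the second half of the time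
- run time (flask): 2.5 h

X has two takers, and per unit of concentration J takes it 18.6 times as fast as D does. This ratio is a selectivity factor. Both steps draw on the same X, and in this scheme the factor gives a rule in logarithms: the decadic logarithm of the share of J left equals the factor times the logarithm of the share of D left.

The reckoning here therefore pays J first. What remains is the allowance of D, the X charged less the J charged, per D charged: 75.0 %. With that share of D gone, the rule puts c(J) at ten to the power −11.2 of its charge, so the allowance stands and X is the limiting reagent.

X then dies away against the remaining D with a half-life of 0.220 h, so 2.5 h takes it down 3.42 powers of ten. Since this half-life is shorter than the run, the hours stay as they are and the charge is what to change.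

D.X lives 75.2 s, less than the run, and a share 9.77 % of it becomes L. The reckoning commits to X has run out first, with conversion 75.0 %, L 7.33 % and Q 67.7 %.

The forecast reads X has run out first, with 75 % of D used, 7.33 % of L and 67.66 % of Q, holding that “the second-order tail has essentially exhausted X”.

The simulation gives X has run out first, with 75.0 % of D used, 7.33 % of L and 67.7 % of Q.

In the flask, D and J both drew on X at the start, and by 0.250 h J stood at 0 %, X.J at 0.0500 M and D at 37.9 %. D then went on taking X until, at 2.50 h, X stood at 0.00747 % of its charge and D at 25.0 %. The neighbour's allowance is 37.0 %, and it converts 37.0 % of its D. Its D left, 63 %, raised to the selectivity factor gives 0.0187 % of J, and J there stood at 0.019 %.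

The numbers of this flask are invented; no experiment stands behind them.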